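The achiral tridepside (rings A, B, C, counted from the dimethoxy end) is cut between ring-B C1 and the carbonyl carbon of the B–C ester. A palladium-catalysed aryloxycarbonylation joins A–B iodide 10, which carries iodine on ring-B C1 between C2–OBn and C6–CH3, to formate 13, the 4-O-formyl derivative of benzyl orsellinate. The formyl carbon of 13 becomes the ester carbonyl, so the C–C bond and the whole B–C depside link arise in one operation without CO gas. The step exploits the orcinol pattern of ring B, which guides iodine to C1, and the chelated 2-OH groups of rings A and C, which need no protection.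

Key step: step 9

Remark: the target SMILES holds no stereocentre and no stereogenic double bond. The compound is achiral, so no step has to set or keep configuration. Ring positions use benzoate numbering (C1 bears the carbonyl group).

Step 1
Reactants: 1 2,3-dimethoxytoluene
Product: 3 3,4-dimethoxy-5-methylphenol, via aryl pinacol boronate 2 (not isolated)
Conditions: [Ir(OMe)(cod)]2 (1.5 mol %), dtbpy (3 mol %), B2pin2 (1.0 equiv), THF, 80 °C; then aq. Oxone, acetone, rt
Reagents that add atoms: bis(pinacolato)diboron, CC1(C)OB(OC1(C)C)B1OC(C)(C)C(C)(C)O1 (Bpin of 2); potassium peroxymonosulfate (Oxone), [K+].[O-]S(=O)(=O)OO (phenol oxygen of 3)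
Why: Iridium-catalysed C–H borylation is sterically governed, so a 1,2,3-trisubstituted arene should react only at C5, the one C–H without an ortho neighbour, and the one-pot oxidation turns C–B into C–OH at the same position.

Step 2
Reactants: 3 3,4-dimethoxy-5-methylphenol
Product: 5 2-hydroxy-4,5-dimethoxy-6-methylbenzaldehyde, via aryl iminium chloride 4 (not isolated)
Conditions: POCl3 (1.5 equiv), DMF, 0 → 50 °C; then ice-water
Reagents that add atoms: N,N-dimethylformamide, CN(C)C=O (formyl carbon); phosphoryl chloride, O=P(Cl)(Cl)Cl (chloride of 4); water, O (carbonyl oxygen)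
Why: In this Vilsmeier–Haack formylation the electrophile should attack C6 of the phenol (ortho to OH, para to the 3-OMe) rather than C2, which is wedged between two oxygen substituents, and hydrolysis of 4 gives the chelated salicylaldehyde.

Step 3
Reactants: 5 2-hydroxy-4,5-dimethoxy-6-methylbenzaldehyde
Product: 6 2-hydroxy-4,5-dimethoxy-6-methylbenzoic acid
Conditions: NaClO2, NaH2PO4, 2-methyl-2-butene, t-BuOH–H2O, rt
Reagents that add atoms: sodium chlorite, [Na+].[O-]Cl=O
Why: The Pinnick oxidation is selective for the aldehyde, and the alkene scavenger removes HOCl before it can chlorinate the electron-rich ring.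

Step 4
Reactants: 7 orcinol (5-methylbenzene-1,3-diol)
Product: 8 4-iodo-5-methylbenzene-1,3-diol
Conditions: NIS (1.0 equiv), MeCN, −20 → 0 °C, dark
Reagents that add atoms: N-iodosuccinimide, O=C1CCC(=O)N1I
Why: Electrophilic aromatic iodination under kinetic, non-basic conditions should go para to one OH and ortho to the other (C4, equivalent to C6 by symmetry) rather than to the doubly flanked C2, and one equivalent at low temperature limits di-iodination.

Step 5
Reactants: 6 2-hydroxy-4,5-dimethoxy-6-methylbenzoic acid; 8 4-iodo-5-methylbenzene-1,3-diol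
Product: 9 3-hydroxy-4-iodo-5-methylphenyl 2-hydroxy-4,5-dimethoxy-6-methylbenzoate
Conditions: DCC (1.1 equiv), 8 (1.5 equiv), dry toluene–THF, rt
Reagents that add atoms: none
Why: In this carbodiimide (Steglich-type) depside esterification the 2,6-disubstituted acyl donor should choose the unhindered, more nucleophilic 1-OH of 8 (two ortho hydrogens) over the 3-OH next to iodine, while the chelated 2-OH of 6 does not compete.

Step 6
Reactants: 9 3-hydroxy-4-iodo-5-methylphenyl 2-hydroxy-4,5-dimethoxy-6-methylbenzoate
Product: 10 3-(benzyloxy)-4-iodo-5-methylphenyl 2-hydroxy-4,5-dimethoxy-6-methylbenzoate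
Conditions: BnBr (1.1 equiv), K2CO3, acetone, rt → 40 °C
Reagents that add atoms: benzyl bromide, BrCc1ccccc1
Why: In this Williamson etherification the ortho-iodophenol OH is the most acidic and the only non-chelated hydroxyl, so weak base should alkylate it selectively while the hindered aryl ester resists carbonate.

Step 7
Reactants: 11 orsellinic acid (2,4-dihydroxy-6-methylbenzoic acid)
Product: 12 benzyl orsellinate (benzyl 2,4-dihydroxy-6-methylbenzoate)
Conditions: BnBr (1.05 equiv), KHCO3, DMF, 40 °C
Reagents that add atoms: benzyl bromide, BrCc1ccccc1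
Why: This is an SN2 alkylation of the carboxylate, because hydrogen carbonate deprotonates only the carboxylic acid and both phenols stay free.

Step 8
Reactants: 12 benzyl orsellinate
Product: 13 benzyl 4-(formyloxy)-2-hydroxy-6-methylbenzoate
Conditions: HCO2H, Ac2O, 60 °C (premix); then 12, NaOAc (cat.), toluene, 0 °C → rt
Reagents that add atoms: formic acid, O=CO (delivered as acetic formic anhydride)
Why: In this O-formylation with a mixed anhydride the more electrophilic formyl carbon is transferred, and only the non-chelated 4-OH reacts.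

Step 9
Reactants: 10 3-(benzyloxy)-4-iodo-5-methylphenyl 2-hydroxy-4,5-dimethoxy-6-methylbenzoate; 13 benzyl 4-(formyloxy)-2-hydroxy-6-methylbenzoate
Product: 15 benzyl 4-{[2-(benzyloxy)-4-[(2-hydroxy-4,5-dimethoxy-6-methylbenzoyl)oxy]-6-methylbenzoyl]oxy}-2-hydroxy-6-methylbenzoate, via carbon monoxide 14 (not isolated), via benzyl orsellinate 12 (not isolated)
Conditions: Pd(OAc)2 (5 mol %), Xantphos (10 mol %), Et3N (2 equiv, slow addition), 13 (1.5 equiv), toluene, sealed tube, 80 °C
Reagents that add atoms: none
Why: Et3N fragments formate 13 in the closed vessel into CO (14) and the phenoxide of 12, Pd(0)/Xantphos inserts into the C–I bond of 10, migratory insertion of CO makes the ring-B C1–C(=O) bond, and the acyl-palladium is captured by the 4-phenoxide of 12 with reductive elimination to the aryl ester. The closest known reaction type is the palladium-catalysed, CO-gas-free carbonylation of aryl halides with aryl formates. No ring is closed and no stereocentre is formed. Chemoselectivity among the phenolic oxygens is needed and is secured because only the 4-OH of 12 is unchelated, the 2-OH groups of rings A and C are hydrogen-bonded to their ortho carbonyl groups and flanked, and the ring-B oxygen is benzylated. The existing A–B ester and the new B–C ester are both 2,6-disubstituted benzoates and should resist transesterification by the weakly basic phenoxide, while the two ortho substituents of the aryl-palladium favour CO insertion over direct C–O coupling. Regiochemistry is fixed by the position of iodine.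

Step 10
Reactants: 15 benzyl 4-{[2-(benzyloxy)-4-[(2-hydroxy-4,5-dimethoxy-6-methylbenzoyl)oxy]-6-methylbenzoyl]oxy}-2-hydroxy-6-methylbenzoate
Product: 16 4-{[2-hydroxy-4-[(2-hydroxy-4,5-dimethoxy-6-methylbenzoyl)oxy]-6-methylbenzoyl]oxy}-2-hydroxy-6-methylbenzoic acid (target)
Conditions: H2 (1 atm), 10 % Pd/C, EtOAc, rt
Reagents that add atoms: none
Why: Catalytic hydrogenolysis cleaves the benzylic C–O bonds of the ether and of the ester in one operation and leaves the aryl ester links and the methoxy groups untouched.

Compound list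
1 | 2,3-dimethoxytoluene | COc1cccc(C)c1OC | starting material
2 | 2-(3,4-dimethoxy-5-methylphenyl)-4,4,5,5-tetramethyl-1,3,2-dioxaborolane | COc1cc(B2OC(C)(C)C(C)(C)O2)cc(C)c1OC | intermediate
3 | 3,4-dimethoxy-5-methylphenol | COc1cc(O)cc(C)c1OC | intermediate
4 | (2-hydroxy-4,5-dimethoxy-6-methylbenzylidene)dimethyliminium chloride | COc1cc(O)c(C=[N+](C)C)c(C)c1OC.[Cl-] | intermediate
5 | 2-hydroxy-4,5-dimethoxy-6-methylbenzaldehyde | COc1cc(O)c(C=O)c(C)c1OC | intermediate
6 | 2-hydroxy-4,5-dimethoxy-6-methylbenzoic acid | COc1cc(O)c(C(=O)O)c(C)c1OC | intermediate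
7 | orcinol (5-methylbenzene-1,3-diol) | Cc1cc(O)cc(O)c1 | starting material
8 | 4-iodo-5-methylbenzene-1,3-diol | Cc1cc(O)cc(O)c1I | intermediate
9 | 3-hydroxy-4-iodo-5-methylphenyl 2-hydroxy-4,5-dimethoxy-6-methylbenzoate | COc1cc(O)c(C(=O)Oc2cc(C)c(I)c(O)c2)c(C)c1OC | intermediate
10 | 3-(benzyloxy)-4-iodo-5-methylphenyl 2-hydroxy-4,5-dimethoxy-6-methylbenzoate | COc1cc(O)c(C(=O)Oc2cc(C)c(I)c(OCc3ccccc3)c2)c(C)c1OC | intermediate
11 | orsellinic acid (2,4-dihydroxy-6-methylbenzoic acid) | Cc1cc(O)cc(O)c1C(=O)O | starting material
12 | benzyl orsellinate (benzyl 2,4-dihydroxy-6-methylbenzoate) | Cc1cc(O)cc(O)c1C(=O)OCc1ccccc1 | intermediate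
13 | benzyl 4-(formyloxy)-2-hydroxy-6-methylbenzoate | Cc1cc(OC=O)cc(O)c1C(=O)OCc1ccccc1 | intermediate
14 | carbon monoxide | [C-]#[O+] | intermediate
15 | benzyl 4-{[2-(benzyloxy)-4-[(2-hydroxy-4,5-dimethoxy-6-methylbenzoyl)oxy]-6-methylbenzoyl]oxy}-2-hydroxy-6-methylbenzoate | COc1cc(O)c(C(=O)Oc2cc(C)c(C(=O)Oc3cc(C)c(C(=O)OCc4ccccc4)c(O)c3)c(OCc3ccccc3)c2)c(C)c1OC | intermediate
16 | 4-{[2-hydroxy-4-[(2-hydroxy-4,5-dimethoxy-6-methylbenzoyl)oxy]-6-methylbenzoyl]oxy}-2-hydroxy-6-methylbenzoic acid | COc1cc(O)c(C(=O)Oc2cc(C)c(C(=O)Oc3cc(C)c(C(=O)O)c(O)c3)c(O)c2)c(C)c1OC | target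

Total step count: 10
Longest linear sequence: 7 (steps 1, 2, 3, 5, 6, 9, 10)

Steps most likely to fail

Step 9. What may go wrong:
- slow turnover of the doubly ortho-substituted, electron-rich aryl-palladium
- acyl scrambling of a depside link by the phenoxide at 80 °C
- intramolecular C–H arylation of the neighbouring benzyl ether before CO is taken up

The fallback sets out from 10 and comes back at 15. Iodine–magnesium exchange (i-PrMgCl·LiCl, 2.2 equiv, the first equivalent being consumed by the ring-A OH, THF, −30 °C) and a CO2 quench should give 2-(benzyloxy)-4-[(2-hydroxy-4,5-dimethoxy-6-methylbenzoyl)oxy]-6-methylbenzoic acid F1. F1 is condensed with the free 4-OH of 12 (TFAA, toluene, rt). The union is then made classically at the ester C–O bond.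

Step 5. What may go wrong:
- poor site selectivity between the two hydroxyl groups of 8
- double acylation
- self-condensation of the activated salicylic acid

The fallback sets out from 8 and comes back at 10.
- The unhindered 1-OH is silylated with bulky TIPSCl/imidazole (DMF, 0 °C) to 2-iodo-3-methyl-5-[(triisopropylsilyl)oxy]phenol F2. A regioisomer can be removed and assigned at this small stage.
- The remaining OH is benzylated (BnBr, K2CO3, acetone) to [3-(benzyloxy)-4-iodo-5-methylphenoxy]triisopropylsilane F3.
- TBAF (THF, 0 °C) frees 3-(benzyloxy)-4-iodo-5-methylphenol F4.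
- The single OH of F4 is esterified with 6 (DCC, toluene).

Step 4. What may go wrong:
- iodination at the position between the two hydroxyl groups
- over-iodination
- oxidative darkening of the free resorcinol

The fallback sets out from 7 and comes back at 8. O-Methylation (Me2SO4, K2CO3, acetone) gives 3,5-dimethoxytoluene F5. Iodination of F5 with NIS (MeCN, rt) goes ortho to the methyl group and para to a methoxy group, giving 2-iodo-1,5-dimethoxy-3-methylbenzene F6. BBr3 (CH2Cl2, −78 → 0 °C) then removes both methyl ethers.

Further compounds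
F1 | step 9 | 2-(benzyloxy)-4-[(2-hydroxy-4,5-dimethoxy-6-methylbenzoyl)oxy]-6-methylbenzoic acid | COc1cc(O)c(C(=O)Oc2cc(C)c(C(=O)O)c(OCc3ccccc3)c2)c(C)c1OC
F2 | step 5 | 2-iodo-3-methyl-5-[(triisopropylsilyl)oxy]phenol | Cc1cc(O[Si](C(C)C)(C(C)C)C(C)C)cc(O)c1I
F3 | step 5 | [3-(benzyloxy)-4-iodo-5-methylphenoxy]triisopropylsilane | Cc1cc(O[Si](C(C)C)(C(C)C)C(C)C)cc(OCc2ccccc2)c1I
F4 | step 5 | 3-(benzyloxy)-4-iodo-5-methylphenol | Cc1cc(O)cc(OCc2ccccc2)c1I
F5 | step 4 | 3,5-dimethoxytoluene | COc1cc(C)cc(OC)c1
F6 | step 4 | 2-iodo-1,5-dimethoxy-3-methylbenzene | COc1cc(C)c(I)c(OC)c1
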